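**Strategy.** Everything rests on cutting the C1–C2 bond of the cyclohexene ring (C1 quaternary carbinol bearing C7, C2 benzoate, C3=C4 alkene, C5 benzoate, C6 carbinol). The cis oxygens on C1, C6 and C5 are O2, O3 and O4 of a 2-alkoxy-D-galactal, and C3=C4 lies where a [3,3] shift deposits its alkene. Heating this glycal, whose sugar C5 carries an (E)-2-benzoyloxyvinyl group, should in one operation open the pyran, form C1–C2, close the carbocycle, fix C1 and C2 and unveil C7 as an aldehyde. Since a 2-acyloxyglycal cannot be reprotected (its enol ketonises), the PMB ethers go onto a thiogalactoside and the enol ether is made last, by sulfoxide elimination.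

Key step: step 10

Remark: compound 1 is taken as a catalogue compound (D-galactose masked as its β-phenylthio glycoside, three routine steps from the free sugar), so sugar C3, C4 and C5 of D-galactose are the only source of chirality.

Conventions: PMB = 4-methoxybenzyl and Bz = benzoyl. "Sugar C1–C7" numbers the pyranose, with C7 the added carbon. Plain C1–C7 numbers the target as in the first paragraph.

Step 1
Reactants: 1 phenyl 1-thio-β-D-galactopyranoside; 2 benzaldehyde dimethyl acetal
Product: 3 phenyl 4,6-O-[(S)-benzylidene]-1-thio-β-D-galactopyranoside (phenyl equatorial on the dioxane)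
Conditions: PhCH(OMe)2, CSA (cat.), MeCN, rt
Reagents that add atoms: benzaldehyde dimethyl acetal (2), COC(OC)c1ccccc1
Why: Acid-catalysed transacetalisation closes the thermodynamically preferred 1,3-dioxane over O4/O6 with the phenyl group equatorial (this sets the acetal carbon) and leaves only O2 and O3 free.

Step 2
Reactants: 3 phenyl 4,6-O-[(S)-benzylidene]-1-thio-β-D-galactopyranoside; 4 4-methoxybenzyl chloride
Product: 5 phenyl 4,6-O-[(S)-benzylidene]-2,3-di-O-PMB-1-thio-β-D-galactopyranoside
Conditions: NaH, PMBCl, DMF, 0 °C → rt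
Reagents that add atoms: 4-methoxybenzyl chloride (4), COc1ccc(CCl)cc1
Why: Williamson etherification of the two remaining hydroxyls leaves the acetal and thioglycoside untouched, and it places the ether on O2 while sugar C2 is still sp3, which is the only practical way to reach the later enol ether.

Step 3
Reactants: 5 phenyl 4,6-O-[(S)-benzylidene]-2,3-di-O-PMB-1-thio-β-D-galactopyranoside
Product: 6 phenyl 2,3-di-O-PMB-1-thio-β-D-galactopyranoside (4,6-diol)
Conditions: AcOH/H2O (4:1), 60 °C
Reagents that add atoms: none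
Why: Mild acid hydrolysis removes the benzylidene acetal, which is far more labile than PMB ethers or the aryl thioglycoside under these conditions.

Step 4
Reactants: 6 phenyl 2,3-di-O-PMB-1-thio-β-D-galactopyranoside
Product: 7 phenyl 2,3-di-O-PMB-1-thio-β-D-galacto-hexodialdo-1,5-pyranoside (C6 aldehyde, 4-OH free; dried azeotropically and used at once)
Conditions: TEMPO (0.2 equiv), PhI(OAc)2 (1.1 equiv), dry CH2Cl2, rt
Reagents that add atoms: none
Why: Oxoammonium oxidation (TEMPO/PhI(OAc)2) is selective for the primary alcohol and spares aryl sulfides, and keeping O4 as a hydroxyl rather than an ester removes the leaving group that would invite E1cB loss across sugar C4–C5 of the aldehyde.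

Step 5
Reactants: 7 phenyl 2,3-di-O-PMB-1-thio-β-D-galacto-hexodialdo-1,5-pyranoside; 8 iodoform
Product: 9 phenyl (E)-6,7-dideoxy-7-iodo-2,3-di-O-PMB-1-thio-β-D-galacto-hept-6-enopyranoside
Conditions: CrCl2 (8 equiv), CHI3 (3 equiv), THF/1,4-dioxane (1:6), 0 °C → rt
Reagents that add atoms: iodoform (8), IC(I)I
Why: In the Takai olefination the gem-dichromium reagent from CHI3 adds to the aldehyde and eliminates to the (E)-iodoalkene; it tolerates the free hydroxyl and is non-basic, so sugar C5 is not epimerised, and any Z isomer is removed by chromatography at this stage.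

Step 6
Reactants: 9 phenyl (E)-6,7-dideoxy-7-iodo-2,3-di-O-PMB-1-thio-β-D-galacto-hept-6-enopyranoside; 10 benzoyl chloride
Product: 11 phenyl (E)-4-O-benzoyl-6,7-dideoxy-7-iodo-2,3-di-O-PMB-1-thio-β-D-galacto-hept-6-enopyranoside
Conditions: BzCl, pyridine, DMAP (cat.), CH2Cl2, 0 °C → rt
Reagents that add atoms: benzoyl chloride (10), O=C(Cl)c1ccccc1
Why: DMAP-catalysed acylation of the axial 4-OH is safe now that sugar C6 is no longer a carbonyl carbon, so the benzoate cannot be lost by β-elimination.

Step 7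
Reactants: 11 phenyl (E)-4-O-benzoyl-6,7-dideoxy-7-iodo-2,3-di-O-PMB-1-thio-β-D-galacto-hept-6-enopyranoside; 12 benzoic acid
Product: 13 phenyl (E)-4,7-di-O-benzoyl-6-deoxy-2,3-di-O-PMB-1-thio-β-D-galacto-hept-6-enopyranoside (E enol benzoate)
Conditions: BzOH, CuI (20 mol %), 1,10-phenanthroline (40 mol %), Cs2CO3, toluene, 90 °C
Reagents that add atoms: benzoic acid (12), O=C(O)c1ccccc1
Why: Ullmann-type C(sp2)–O coupling of a vinyl iodide with a carboxylate at monovalent copper proceeds with retention of alkene geometry, and in the E iodide H6 and iodine are cis, so base-induced anti elimination to the alkyne is disfavoured.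

Step 8
Reactants: 13 phenyl (E)-4,7-di-O-benzoyl-6-deoxy-2,3-di-O-PMB-1-thio-β-D-galacto-hept-6-enopyranoside
Product: 14 the corresponding β-glycosyl phenyl sulfoxide (both configurations at sulfur)
Conditions: mCPBA (1.0 equiv), CH2Cl2, −78 °C
Reagents that add atoms: mCPBA, O=C(OO)c1cccc(Cl)c1
Why: In this chemoselective sulfide oxidation one equivalent of peracid at −78 °C attacks sulfur much faster than the enol ester alkene or the anisyl rings and stops at the sulfoxide, and the new sulfur stereocentre is irrelevant because both epimers can eliminate.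

Step 9
Reactants: 14 β-glycosyl phenyl sulfoxide
Product: 15 (E)-1,5-anhydro-4,7-di-O-benzoyl-6-deoxy-2,3-di-O-PMB-D-lyxo-hepta-1,6-dienitol (4-O-benzoyl-2,3-di-O-PMB-2-hydroxy-D-galactal with an (E)-2-benzoyloxyvinyl group on sugar C5)
Conditions: toluene, iPr2NEt, 110 °C
Reagents that add atoms: none
Why: Thermal syn (Ei) elimination of a glycosyl sulfoxide is a known entry to 2-oxygenated glycals, since the equatorial β-sulfinyl group is cis to axial H2, H2 is the only β-hydrogen, and the neutral medium spares the acid-labile product.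

Step 10
Reactants: 15 (E)-1,5-anhydro-4,7-di-O-benzoyl-6-deoxy-2,3-di-O-PMB-D-lyxo-hepta-1,6-dienitol
Product: 16 (1R,2S,5S,6S)-2,5-bis(benzoyloxy)-1,6-bis(4-methoxybenzyloxy)cyclohex-3-ene-1-carbaldehyde (O1, O6, O5 on one face; O2 and CHO on the other)
Conditions: 1,2-dichlorobenzene (0.02 M, degassed), 2,6-di-tert-butyl-4-methylpyridine (0.2 equiv), BHT (cat.), silylated sealed tube, 190–210 °C
Reagents that add atoms: none
Why: Aliphatic Claisen rearrangement: the allyl vinyl ether sugar C2=C1–O5–C5–C6=C7 embedded in 15 undergoes a concerted suprafacial [3,3] shift that makes the sugar C2–C7 bond (C1–C2), breaks C5–O5, moves the alkene to sugar C5=C6 (C4=C3) and turns C1–O5 into the C7 aldehyde. The closest known reaction is the thermal carbocyclisation of 5-vinyl glycals to cyclohexene carbaldehydes; here both bond-forming carbons carry oxygen, an oxygen donor on the allyl terminus is known to lower Claisen barriers, and carbonyl formation makes the shift irreversible. The six-membered carbocycle (sugar C2, C3, C4, C5, C6, C7) is closed pericyclically by the new sigma bond while the pyran opens, and because the C3–C4 tether links both termini only a boat, bicyclo[2.2.2]octane-like transition state is possible. C1 is set by chirality transfer from sugar C5: the vinyl group reaches sugar C2 only from the β face on which it stands, which leaves O1 cis to O6 and O5 and the formyl group on the opposite face. C2 is set by alkene geometry: in this boat the E substituent of sugar C7 points towards the C1–O5 bridge and the Z hydrogen towards sugar C3, so the benzoate ends cis to the formyl group and trans to O1, and the E purity secured in steps 5 and 7 is the controlling element. The rearrangement must outrun acid-triggered allylic loss of the 3-OPMB group and loss of benzoic acid from the bis-allylic product, which is secured by an ether rather than an ester at O3, the absence of an α-hydrogen in 16, the hindered pyridine in silylated glass, and the galacto configuration, in which the ring flip that makes the vinyl group axial also makes O4 equatorial.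

Step 11
Reactants: 16 (1R,2S,5S,6S)-2,5-bis(benzoyloxy)-1,6-bis(4-methoxybenzyloxy)cyclohex-3-ene-1-carbaldehyde
Product: 17 [(1R,2S,5S,6S)-2,5-bis(benzoyloxy)-1,6-bis(4-methoxybenzyloxy)cyclohex-3-en-1-yl]methanol
Conditions: NaBH4, MeOH/CH2Cl2 (1:1), −20 °C
Reagents that add atoms: none
Why: Borohydride reduction of the non-enolisable aldehyde is much faster than attack on benzoates at low temperature, and a possible O2→O7 benzoyl shift in the alkoxide is harmless because both oxygens are benzoates after step 12.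

Step 12
Reactants: 17 [(1R,2S,5S,6S)-2,5-bis(benzoyloxy)-1,6-bis(4-methoxybenzyloxy)cyclohex-3-en-1-yl]methanol; 10 benzoyl chloride
Product: 18 [(1R,2S,5S,6S)-2,5-bis(benzoyloxy)-1,6-bis(4-methoxybenzyloxy)cyclohex-3-en-1-yl]methyl benzoate
Conditions: BzCl, pyridine, DMAP (cat.), CH2Cl2, 0 °C → rt
Reagents that add atoms: benzoyl chloride (10), O=C(Cl)c1ccccc1
Why: DMAP-catalysed acylation of the only free hydroxyl gives the same tribenzoate whether that hydroxyl sits on C7 or, after migration, on C2.

Step 13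
Reactants: 18 [(1R,2S,5S,6S)-2,5-bis(benzoyloxy)-1,6-bis(4-methoxybenzyloxy)cyclohex-3-en-1-yl]methyl benzoate
Product: 19 [(1S,2S,5S,6S)-2,5-bis(benzoyloxy)-1,6-dihydroxycyclohex-3-en-1-yl]methyl benzoate (CNP0128482.4)
Conditions: DDQ (3 equiv), CH2Cl2/pH 7 buffer (10:1), 0 °C → rt
Reagents that add atoms: none
Why: Oxidative PMB cleavage (hydride abstraction from the anisyl CH2 by DDQ, then hydrolysis of the oxocarbenium ion) runs at neutral pH, so the three benzoates neither cleave nor migrate, the alkene is untouched and no stereocentre is involved; the C1 descriptor changes only through ligand priorities.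

**Compound list**

1 | phenyl 1-thio-β-D-galactopyranoside | OC[C@H]1O[C@@H](Sc2ccccc2)[C@H](O)[C@@H](O)[C@H]1O | starting material
2 | benzaldehyde dimethyl acetal | COC(OC)c1ccccc1 | starting material
3 | phenyl 4,6-O-[(S)-benzylidene]-1-thio-β-D-galactopyranoside | c1ccccc1[C@H]1OC[C@H]2O[C@@H](Sc3ccccc3)[C@H](O)[C@@H](O)[C@H]2O1 | intermediate
4 | 4-methoxybenzyl chloride | COc1ccc(CCl)cc1 | starting material
5 | phenyl 4,6-O-[(S)-benzylidene]-2,3-di-O-PMB-1-thio-β-D-galactopyranoside | c1ccccc1[C@H]1OC[C@H]2O[C@@H](Sc3ccccc3)[C@H](OCc3ccc(OC)cc3)[C@@H](OCc3ccc(OC)cc3)[C@H]2O1 | intermediate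
6 | phenyl 2,3-di-O-PMB-1-thio-β-D-galactopyranoside | OC[C@H]1O[C@@H](Sc2ccccc2)[C@H](OCc2ccc(OC)cc2)[C@@H](OCc2ccc(OC)cc2)[C@H]1O | intermediate
7 | phenyl 2,3-di-O-PMB-1-thio-β-D-galacto-hexodialdo-1,5-pyranoside | O=C[C@H]1O[C@@H](Sc2ccccc2)[C@H](OCc2ccc(OC)cc2)[C@@H](OCc2ccc(OC)cc2)[C@H]1O | intermediate
8 | iodoform | IC(I)I | starting material
9 | phenyl (E)-6,7-dideoxy-7-iodo-2,3-di-O-PMB-1-thio-β-D-galacto-hept-6-enopyranoside | I/C=C/[C@H]1O[C@@H](Sc2ccccc2)[C@H](OCc2ccc(OC)cc2)[C@@H](OCc2ccc(OC)cc2)[C@H]1O | intermediate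
10 | benzoyl chloride | O=C(Cl)c1ccccc1 | starting material
11 | phenyl (E)-4-O-benzoyl-6,7-dideoxy-7-iodo-2,3-di-O-PMB-1-thio-β-D-galacto-hept-6-enopyranoside | I/C=C/[C@H]1O[C@@H](Sc2ccccc2)[C@H](OCc2ccc(OC)cc2)[C@@H](OCc2ccc(OC)cc2)[C@H]1OC(=O)c1ccccc1 | intermediate
12 | benzoic acid | O=C(O)c1ccccc1 | starting material
13 | phenyl (E)-4,7-di-O-benzoyl-6-deoxy-2,3-di-O-PMB-1-thio-β-D-galacto-hept-6-enopyranoside | O=C(c1ccccc1)O/C=C/[C@H]1O[C@@H](Sc2ccccc2)[C@H](OCc2ccc(OC)cc2)[C@@H](OCc2ccc(OC)cc2)[C@H]1OC(=O)c1ccccc1 | intermediate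
14 | S-oxide of 13 (β-glycosyl phenyl sulfoxide, both sulfur epimers) | O=C(c1ccccc1)O/C=C/[C@H]1O[C@@H](S(=O)c2ccccc2)[C@H](OCc2ccc(OC)cc2)[C@@H](OCc2ccc(OC)cc2)[C@H]1OC(=O)c1ccccc1 | intermediate
15 | (E)-1,5-anhydro-4,7-di-O-benzoyl-6-deoxy-2,3-di-O-PMB-D-lyxo-hepta-1,6-dienitol | C1=C(OCc2ccc(OC)cc2)[C@@H](OCc2ccc(OC)cc2)[C@@H](OC(=O)c2ccccc2)[C@H](O1)/C=C/OC(=O)c1ccccc1 | intermediate
16 | (1R,2S,5S,6S)-2,5-bis(benzoyloxy)-1,6-bis(4-methoxybenzyloxy)cyclohex-3-ene-1-carbaldehyde | O=C[C@@]1(OCc2ccc(OC)cc2)[C@@H](OC(=O)c2ccccc2)C=C[C@H](OC(=O)c2ccccc2)[C@@H]1OCc1ccc(OC)cc1 | intermediate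
17 | [(1R,2S,5S,6S)-2,5-bis(benzoyloxy)-1,6-bis(4-methoxybenzyloxy)cyclohex-3-en-1-yl]methanol | OC[C@@]1(OCc2ccc(OC)cc2)[C@@H](OC(=O)c2ccccc2)C=C[C@H](OC(=O)c2ccccc2)[C@@H]1OCc1ccc(OC)cc1 | intermediate
18 | [(1R,2S,5S,6S)-2,5-bis(benzoyloxy)-1,6-bis(4-methoxybenzyloxy)cyclohex-3-en-1-yl]methyl benzoate | O=C(OC[C@@]1(OCc2ccc(OC)cc2)[C@@H](OC(=O)c2ccccc2)C=C[C@H](OC(=O)c2ccccc2)[C@@H]1OCc1ccc(OC)cc1)c1ccccc1 | intermediate
19 | [(1S,2S,5S,6S)-2,5-bis(benzoyloxy)-1,6-dihydroxycyclohex-3-en-1-yl]methyl benzoate | O=C(OC[C@@]1(O)[C@@H](OC(=O)c2ccccc2)C=C[C@H](OC(=O)c2ccccc2)[C@@H]1O)c1ccccc1 | target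

Total step count: 13. Longest linear sequence: 13 steps (1 → 19).

**Steps most likely to fail**

Step 10. At the temperature the boat transition state demands, the rearrangement may be overtaken by decomposition. The likely modes are allylic ionisation at sugar C3, thermal loss of benzoic acid followed by aromatisation, and allylic transposition of the product benzoates. The fallback sets out from 13 and returns at 17. It lowers the barrier by moving to the ketene acetal oxidation level, an Ireland–Claisen ring contraction of a vinyl lactone, which is known to pass through the same enforced boat at far lower temperature. Thioglycoside 13 is hydrolysed (NIS, acetone/H2O, 0 °C) to the hemiacetal F1. This is oxidised (Dess–Martin periodinane, CH2Cl2) to the 1,5-lactone F2. Soft enolisation (TBSOTf, Et3N, toluene, rt) avoids a free enolate and hence β-elimination of O3, and gives the silyl ketene acetal F3. This should rearrange between rt and 80 °C to the TBS ester F4. Mild hydrolysis (AcOH/THF/H2O) gives the carboxylic acid F5. BH3·SMe2 (THF, 0 °C) reduces acids faster than benzoates or the deactivated alkene and delivers 17.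

Step 7. The weakly nucleophilic benzoate may couple too slowly. Reduction or homocoupling of the vinyl iodide, erosion of the alkene geometry, or carbonate-induced ester cleavage could then take over at 90 °C. The fallback sets out from 11 and returns at 13. It reverses the polarity of the vinyl partner and uses an oxidative Chan–Lam-type coupling. Miyaura borylation (B2pin2, PdCl2(dppf), KOAc, 1,4-dioxane, 80 °C) converts 11 with retention into the (E)-alkenyl pinacol boronate F6. KHF2 (MeOH/H2O) gives the potassium alkenyltrifluoroborate F7. Coupling with benzoic acid 12 (CuBr cat., DMAP, 4 Å molecular sieves, O2, CH2Cl2, 40 °C) forms the enol benzoate 13 under nearly neutral conditions.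

Step 9. The syn elimination may be overtaken by heterolysis of the anomeric C–S bond (sulfoxide to sulfenate isomerisation) or spoiled by re-addition of the released sulfenic acid to the electron-rich enol ether. The fallback sets out from 13 and returns at 15. It replaces the Ei process with the classical anti E2 elimination of a glycosyl halide. Thioglycoside 13 is treated with the chlorosulfonium reagent made from Ph2SO and (COCl)2 (CH2Cl2, −78 → 0 °C, cyclohexene as trap for the sulfenyl chloride) to give the α-glycosyl chloride F8. Its axial chloride is antiperiplanar to axial H2, so DBU (CH2Cl2, 0 °C → rt) should give 15.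

**Further compounds**

F1 | step 10 | (E)-4,7-di-O-benzoyl-6-deoxy-2,3-di-O-PMB-D-galacto-hept-6-enopyranose (hemiacetal, both anomers) | O=C(c1ccccc1)O/C=C/[C@H]1OC(O)[C@H](OCc2ccc(OC)cc2)[C@@H](OCc2ccc(OC)cc2)[C@H]1OC(=O)c1ccccc1
F2 | step 10 | (E)-4,7-di-O-benzoyl-6-deoxy-2,3-di-O-PMB-D-galacto-hept-6-enono-1,5-lactone | O=C(c1ccccc1)O/C=C/[C@H]1OC(=O)[C@H](OCc2ccc(OC)cc2)[C@@H](OCc2ccc(OC)cc2)[C@H]1OC(=O)c1ccccc1
F3 | step 10 | tert-butyldimethylsilyl ketene acetal of F2 (1-silyloxy analogue of 15) | O=C(c1ccccc1)O/C=C/[C@H]1OC(O[Si](C)(C)C(C)(C)C)=C(OCc2ccc(OC)cc2)[C@@H](OCc2ccc(OC)cc2)[C@H]1OC(=O)c1ccccc1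
F4 | step 10 | tert-butyldimethylsilyl 2,5-bis(benzoyloxy)-1,6-bis(4-methoxybenzyloxy)cyclohex-3-ene-1-carboxylate (configuration as 16) | CC(C)(C)[Si](C)(C)OC(=O)[C@@]1(OCc2ccc(OC)cc2)[C@@H](OC(=O)c2ccccc2)C=C[C@H](OC(=O)c2ccccc2)[C@@H]1OCc1ccc(OC)cc1
F5 | step 10 | 2,5-bis(benzoyloxy)-1,6-bis(4-methoxybenzyloxy)cyclohex-3-ene-1-carboxylic acid (configuration as 16) | OC(=O)[C@@]1(OCc2ccc(OC)cc2)[C@@H](OC(=O)c2ccccc2)C=C[C@H](OC(=O)c2ccccc2)[C@@H]1OCc1ccc(OC)cc1
F6 | step 7 | (E)-alkenyl pinacol boronate corresponding to 11 (Bpin in place of iodine) | CC1(C)OB(/C=C/[C@H]2O[C@@H](Sc3ccccc3)[C@H](OCc3ccc(OC)cc3)[C@@H](OCc3ccc(OC)cc3)[C@H]2OC(=O)c2ccccc2)OC1(C)C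
F7 | step 7 | potassium (E)-alkenyltrifluoroborate corresponding to 11 | [K+].F[B-](F)(F)/C=C/[C@H]1O[C@@H](Sc2ccccc2)[C@H](OCc2ccc(OC)cc2)[C@@H](OCc2ccc(OC)cc2)[C@H]1OC(=O)c1ccccc1
F8 | step 9 | (E)-4,7-di-O-benzoyl-6-deoxy-2,3-di-O-PMB-α-D-galacto-hept-6-enopyranosyl chloride | O=C(c1ccccc1)O/C=C/[C@H]1O[C@H](Cl)[C@H](OCc2ccc(OC)cc2)[C@@H](OCc2ccc(OC)cc2)[C@H]1OC(=O)c1ccccc1
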